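## Retrosynthetic overview

1. Target 27 ← desilylation and C2 oxidation ← Nozaki–Hiyama–Kishi macrocyclisation (C1–C2) of a ring-A vinyl iodide onto a cis-epoxy aldehyde; the carbocycle is closed last.
2. C3/C4 cis-epoxide ← Sharpless epoxidation of the Z-allylic alcohol; oxepane ← 7-exo opening of a Shi epoxide (C7/C8) by the C20 hydroxyl.
3. C8–C9 ← B-alkyl Suzuki coupling of the ring vinyl group with a neryl-acetate-derived 1,1-dibromoalkene, then methylation (E-trisubstituted alkene).
4. Ring A ← organocatalytic asymmetric Diels–Alder reaction of tiglic aldehyde with a 2-silyloxydiene (sets quaternary C11 and C12, the first stereocentres); C14 by Luche reduction.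
5. Ring order: ring A (Diels–Alder) → oxepane (epoxide opening) → twelve-membered carbocycle (NHK).

Locant key (target skeleton, used throughout): carbocycle C1–C11 plus C15; C1=C15 is the ring-A alkene; C2 ketone; C3–C4 epoxide (methyl on C4); C7 carbinol; C8 tertiary ether carbon (methyl); C11 quaternary (methyl); C12 CH–CH3; C13 CH2; C14 ring carbinol; C20 is the CH2 on C15, bridged through O to C8. Target configuration: 3R,4R,7R,8S,11R,12S,14R. TBS = tert-butyldimethylsilyl, TES = triethylsilyl.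

Assumption: the sense of induction of the new Diels–Alder catalyst cannot be known in advance; the catalyst enantiomer that gives adduct 6 as drawn is the one used and is written here as (S,S).

## Route

Step 1
Reactants: 1 2-(TBS-oxy)acetaldehyde; 2 1-(triphenylphosphoranylidene)propan-2-one
Product: 3 (E)-5-(TBS-oxy)pent-3-en-2-one
Conditions: CH2Cl2, rt
Reagents that add atoms: none
Why: Wittig olefination with a stabilised ylide gives the E-enone reliably.

Step 2
Reactants: 3 (E)-5-(TBS-oxy)pent-3-en-2-one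
Product: 4 (E)-2,5-bis(TBS-oxy)penta-1,3-diene
Conditions: TBSOTf, Et3N, CH2Cl2, 0 °C
Reagents that add atoms: tert-butyldimethylsilyl triflate, CC(C)(C)[Si](C)(C)OS(=O)(=O)C(F)(F)F
Why: Soft enolisation of the methyl ketone (silyl dienol ether formation) gives the cross-conjugated 2-silyloxydiene with the E alkene intact.

Step 3
Reactants: 4 (E)-2,5-bis(TBS-oxy)penta-1,3-diene; 5 (E)-2-methylbut-2-enal (tiglic aldehyde)
Product: 6 (1R,2S,6S)-4-(TBS-oxy)-2-[(TBS-oxy)methyl]-1,6-dimethylcyclohex-3-ene-1-carbaldehyde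
Conditions: (S,S)-IDPi Brønsted acid (BINOL-derived imidodiphosphorimidate, 3 mol %), 4 (1.3 equiv), toluene, −60 → −40 °C
Reagents that add atoms: none
Why: Proposed new method: a confined imidodiphosphorimidate acid is silylated in situ by a trace of 4, and the resulting silylium/chiral-anion pair activates the carbonyl of the α,β-disubstituted enal 5; the CH2 terminus of 4 (future C13) attacks the β-carbon (future C12) and the C15–C11 bond closes in the same ion pair in a concerted asynchronous [4+2] with both directing effects of the diene matched, so the E geometry of 5 becomes the cis C11/C12 methyl pair while the anion shields one enal face and fixes the absolute configuration of quaternary C11 and of C12 (the C15 centre, drawn endo, is erased in step 9); the closest known reaction types are imidodiphosphorimidate/silylium-catalysed asymmetric Diels–Alder reactions of α,β-unsaturated carbonyl compounds with simple dienes and oxazaborolidinium-catalysed Diels–Alder reactions of 2-substituted enals with 2-silyloxydienes.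

Step 4
Reactants: 6 Diels–Alder aldehyde
Product: 7 (1R,2S,6S)-1-ethenyl-4-(TBS-oxy)-2-[(TBS-oxy)methyl]-1,6-dimethylcyclohex-3-ene
Conditions: Ph3PCH3Br, KN(SiMe3)2, THF, 0 °C → rt
Reagents that add atoms: methyltriphenylphosphonium bromide, C[P+](c1ccccc1)(c1ccccc1)c1ccccc1.[Br-]
Why: Wittig methylenation of the non-enolisable neopentyl aldehyde installs the vinyl group (C10=C9) without touching the silyl enol ether or the quaternary centre.

Step 5
Reactants: 8 neryl acetate
Product: 10 (2Z)-3-methyl-6-oxohex-2-en-1-yl acetate, via secondary ozonide 9 (not isolated)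
Conditions: O3 (1.0 equiv), CH2Cl2, −78 °C; then Me2S, −78 °C → rt
Reagents that add atoms: ozone, [O-][O+]=O
Why: Ozonolysis is selective for the electron-rich terminal trisubstituted alkene because the other alkene is deactivated by the allylic acetate, and the Z alkene (future C3=C4) is untouched.

Step 6
Reactants: 10 (2Z)-3-methyl-6-oxohex-2-en-1-yl acetate
Product: 11 (2Z)-7,7-dibromo-3-methylhepta-2,6-dien-1-yl acetate
Conditions: CBr4, PPh3, Zn, CH2Cl2, rt; then 10, 0 °C
Reagents that add atoms: carbon tetrabromide, BrC(Br)(Br)Br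
Why: Ramirez (Corey–Fuchs) dibromo-olefination of the aldehyde adds the future C8 as a 1,1-dibromoalkene under neutral conditions that tolerate the acetate.

Step 7
Reactants: 7 vinylcyclohexene; 11 1,1-dibromoalkene
Product: 13 (2Z,6Z)-7-bromo-3-methyl-9-[ring]nona-2,6-dien-1-yl acetate (ring = (1R,2S,6S)-4-(TBS-oxy)-2-[(TBS-oxy)methyl]-1,6-dimethylcyclohex-3-en-1-yl), via B-alkyl-9-BBN borane 12 (not isolated)
Conditions: 9-BBN, THF, 0 °C → rt; then 11, Pd(dppf)Cl2 (5 mol %), AsPh3, aq. K3PO4, DMF/THF, rt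
Reagents that add atoms: none
Why: Anti-Markovnikov hydroboration of the vinyl group followed by B-alkyl Suzuki–Miyaura coupling, in which zerovalent palladium inserts selectively into the less hindered C–Br bond trans to the chain, forms C8–C9 trans to C6 and leaves the cis bromide.

Step 8
Reactants: 13 (Z)-bromoalkene
Product: 14 (2Z,6E)-3,7-dimethyl-9-[ring]nona-2,6-dien-1-yl acetate (same ring as in 13)
Conditions: Me2Zn, Pd(PtBu3)2 (3 mol %), THF, 0 °C → rt
Reagents that add atoms: dimethylzinc, C[Zn]C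
Why: Negishi methylation of the alkenyl bromide proceeds with retention under Pd(PtBu3)2, giving the E-trisubstituted C7=C8 alkene; the acetate and silyl enol ether do not react with the dialkylzinc.

Step 9
Reactants: 14 silyl enol ether triene
Product: 15 (2Z,6E)-9-[(1R,6S)-2-[(TBS-oxy)methyl]-1,6-dimethyl-4-oxocyclohex-2-en-1-yl]-3,7-dimethylnona-2,6-dien-1-yl acetate
Conditions: Pd(OAc)2 (1.05 equiv), MeCN/DMSO, 40 °C
Reagents that add atoms: none
Why: Saegusa–Ito oxidation: divalent palladium converts the regiodefined silyl enol ether into a palladium enolate, and β-hydride elimination of the C15–H gives the C1=C15 enone and erases the C15 centre.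

Step 10
Reactants: 15 enone
Product: 16 α-iodoenone (3-iodo analogue of 15)
Conditions: I2, pyridine/CH2Cl2, DMAP (cat.), rt, dark
Reagents that add atoms: iodine, II
Why: Johnson-type α-iodination of the enone by amine conjugate addition, iodination and elimination functionalises only C1, because the isolated alkenes add iodine reversibly and have no internal nucleophile.

Step 11
Reactants: 16 α-iodoenone
Product: 17 (2Z,6E)-9-[(1R,4R,6S)-2-[(TBS-oxy)methyl]-4-hydroxy-3-iodo-1,6-dimethylcyclohex-2-en-1-yl]-3,7-dimethylnona-2,6-dien-1-yl acetate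
Conditions: NaBH4, CeCl3·7H2O, MeOH, −40 °C
Reagents that add atoms: none
Why: Luche 1,2-reduction, in which hydride attacks axially on the half-chair with the C12 methyl equatorial and anti to the axial C11 methyl, gives the equatorial C14 alcohol cis to the C12 methyl (14R), as in the carvone to cis-carveol case.

Step 12
Reactants: 17 iodo allylic alcohol
Product: 18 (7R,8R)-epoxide of 17
Conditions: D-fructose-derived Shi ketone (30 mol %), Oxone (2KHSO5·KHSO4·K2SO4), K2CO3, Bu4NHSO4, MeCN/dimethoxymethane/aq. Na2B4O7 buffer, 0 °C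
Reagents that add atoms: potassium peroxymonosulfate (active component of Oxone), [K+].[O-]S(=O)(=O)OO
Why: Shi epoxidation through the spiro dioxirane transition state gives the (R,R)-epoxide of the E-trisubstituted C7=C8 alkene under catalyst control; the C3=C4 alkene is deactivated by the allylic acetate and the C1=C15 alkene by iodine and hindrance.

Step 13
Reactants: 18 (7R,8R)-epoxide
Product: 20 oxepane diol (C8–O–C20 ether with free C7 and C14 hydroxyls), via desilylated epoxy diol 19 (not isolated)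
Conditions: TBAF, AcOH, THF, 0 °C; then camphorsulfonic acid (10 mol %), CH2Cl2, 0 °C
Reagents that add atoms: none
Why: Fluoride frees the C20 hydroxyl, and acid-catalysed 7-exo-tet epoxide opening at the tertiary carbon C8 (favoured electronically and over the 8-endo mode) proceeds with inversion to set 8S while C7 keeps its R configuration as the free carbinol.

Step 14
Reactants: 20 oxepane diol
Product: 21 bis-TES ether of 20 (C7 and C14 O-TES)
Conditions: TESOTf, 2,6-lutidine, CH2Cl2, −78 → 0 °C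
Reagents that add atoms: triethylsilyl triflate, CC[Si](CC)(CC)OS(=O)(=O)C(F)(F)F
Why: Silylation masks both secondary alcohols so that the C7 oxygen cannot open the later C3/C4 epoxide (5-exo) and C14 is not oxidised in steps 17 and 19.

Step 15
Reactants: 21 bis-TES acetate
Product: 22 Z-allylic alcohol (C2–OH)
Conditions: K2CO3 (cat.), MeOH, 0 °C
Reagents that add atoms: none
Why: Mild methanolysis (transesterification) removes the primary acetate without cleaving the TES ethers or the vinyl iodide.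

Step 16
Reactants: 22 Z-allylic alcohol
Product: 23 (3S,4R)-epoxy alcohol (cis-epoxide, the centres that become 3R,4R in the ketone)
Conditions: Ti(OiPr)4 (20 mol %), L-(+)-diethyl tartrate (25 mol %), t-BuOOH, 4 Å molecular sieves, CH2Cl2, −20 °C
Reagents that add atoms: tert-butyl hydroperoxide, CC(C)(C)OO
Why: Sharpless asymmetric epoxidation with the tetravalent titanium/L-(+)-tartrate catalyst delivers oxygen to the nerol-type Z-allylic alcohol with the same facial sense as nerol to (2S,3R)-epoxynerol, and the concerted transfer keeps the cis relationship of C2 and C5.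

Step 17
Reactants: 23 epoxy alcohol
Product: 24 cis-epoxy aldehyde
Conditions: Dess–Martin periodinane, NaHCO3, CH2Cl2, 0 °C
Reagents that add atoms: none
Why: Buffered Dess–Martin oxidation converts the only free alcohol into the aldehyde without epimerising or opening the α,β-epoxide.

Step 18
Reactants: 24 epoxy aldehyde
Product: 25 macrocyclic epoxy alcohol (C1–C2 bond formed, C2 epimer mixture)
Conditions: CrCl2 (10 equiv), NiCl2 (2 mol %), DMSO/THF, rt, 1 mM, slow addition
Reagents that add atoms: none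
Why: Nozaki–Hiyama–Kishi macrocyclisation: zerovalent nickel inserts into the vinyl iodide, transmetalation to trivalent chromium gives an alkenylchromium that adds chemoselectively to the aldehyde at high dilution, helped by the preformed oxepane and cis-epoxide; the C2 carbinol configuration is irrelevant.

Step 19
Reactants: 25 macrocyclic epoxy alcohol
Product: 26 macrocyclic epoxy ketone bis-TES ether
Conditions: Dess–Martin periodinane, NaHCO3, CH2Cl2, 0 °C → rt
Reagents that add atoms: none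
Why: Dess–Martin oxidation of the single free (allylic, epoxy) carbinol gives the C2 ketone and converges both C2 epimers.

Step 20
Reactants: 26 macrocyclic epoxy ketone bis-TES ether
Product: 27 target CNP0316768.3
Conditions: HF·pyridine, pyridine, THF, 0 °C
Reagents that add atoms: none
Why: Buffered fluoride desilylation frees the C7 and C14 hydroxyls without opening the deactivated α,β-epoxy ketone.

## Compound list

1 | 2-(tert-butyldimethylsilyloxy)acetaldehyde | CC(C)(C)[Si](C)(C)OCC=O | starting material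
2 | 1-(triphenylphosphoranylidene)propan-2-one | CC(=O)C=P(c1ccccc1)(c1ccccc1)c1ccccc1 | starting material
3 | (E)-5-(tert-butyldimethylsilyloxy)pent-3-en-2-one | CC(=O)/C=C/CO[Si](C)(C)C(C)(C)C | intermediate
4 | (E)-2,5-bis(tert-butyldimethylsilyloxy)penta-1,3-diene | C=C(O[Si](C)(C)C(C)(C)C)/C=C/CO[Si](C)(C)C(C)(C)C | intermediate
5 | (E)-2-methylbut-2-enal (tiglic aldehyde) | C/C=C(\C)C=O | starting material
6 | (1R,2S,6S)-4-(tert-butyldimethylsilyloxy)-2-[(tert-butyldimethylsilyloxy)methyl]-1,6-dimethylcyclohex-3-ene-1-carbaldehyde | O=C[C@]1(C)[C@@H](C)CC(O[Si](C)(C)C(C)(C)C)=C[C@@H]1CO[Si](C)(C)C(C)(C)C | intermediate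
7 | (1R,2S,6S)-1-ethenyl-4-(tert-butyldimethylsilyloxy)-2-[(tert-butyldimethylsilyloxy)methyl]-1,6-dimethylcyclohex-3-ene | C=C[C@]1(C)[C@@H](C)CC(O[Si](C)(C)C(C)(C)C)=C[C@@H]1CO[Si](C)(C)C(C)(C)C | intermediate
8 | neryl acetate, (2Z)-3,7-dimethylocta-2,6-dien-1-yl acetate | CC(C)=CCC/C(C)=C\COC(C)=O | starting material
9 | secondary ozonide of 8 at the terminal alkene (3,3-dimethyl-1,2,4-trioxolane bearing the (3Z)-5-acetoxy-3-methylpent-3-enyl chain at C5) | CC1(C)OOC(CC/C(C)=C\COC(C)=O)O1 | intermediate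
10 | (2Z)-3-methyl-6-oxohex-2-en-1-yl acetate | O=CCC/C(C)=C\COC(C)=O | intermediate
11 | (2Z)-7,7-dibromo-3-methylhepta-2,6-dien-1-yl acetate | BrC(Br)=CCC/C(C)=C\COC(C)=O | intermediate
12 | 9-{2-[(1R,2S,6S)-4-(TBS-oxy)-2-[(TBS-oxy)methyl]-1,6-dimethylcyclohex-3-en-1-yl]ethyl}-9-borabicyclo[3.3.1]nonane | B1(CC[C@]2(C)[C@@H](C)CC(O[Si](C)(C)C(C)(C)C)=C[C@@H]2CO[Si](C)(C)C(C)(C)C)C3CCCC1CCC3 | intermediate
13 | (2Z,6Z)-7-bromo-9-[(1R,2S,6S)-4-(TBS-oxy)-2-[(TBS-oxy)methyl]-1,6-dimethylcyclohex-3-en-1-yl]-3-methylnona-2,6-dien-1-yl acetate | CC(=O)OC/C=C(C)\CC/C=C(Br)/CC[C@]1(C)[C@@H](C)CC(O[Si](C)(C)C(C)(C)C)=C[C@@H]1CO[Si](C)(C)C(C)(C)C | intermediate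
14 | (2Z,6E)-9-[(1R,2S,6S)-4-(TBS-oxy)-2-[(TBS-oxy)methyl]-1,6-dimethylcyclohex-3-en-1-yl]-3,7-dimethylnona-2,6-dien-1-yl acetate | CC(=O)OC/C=C(C)\CC/C=C(C)/CC[C@]1(C)[C@@H](C)CC(O[Si](C)(C)C(C)(C)C)=C[C@@H]1CO[Si](C)(C)C(C)(C)C | intermediate
15 | (2Z,6E)-9-[(1R,6S)-2-[(TBS-oxy)methyl]-1,6-dimethyl-4-oxocyclohex-2-en-1-yl]-3,7-dimethylnona-2,6-dien-1-yl acetate | CC(=O)OC/C=C(C)\CC/C=C(C)/CC[C@]1(C)[C@@H](C)CC(=O)C=C1CO[Si](C)(C)C(C)(C)C | intermediate
16 | (2Z,6E)-9-[(1R,6S)-2-[(TBS-oxy)methyl]-3-iodo-1,6-dimethyl-4-oxocyclohex-2-en-1-yl]-3,7-dimethylnona-2,6-dien-1-yl acetate | CC(=O)OC/C=C(C)\CC/C=C(C)/CC[C@]1(C)[C@@H](C)CC(=O)C(I)=C1CO[Si](C)(C)C(C)(C)C | intermediate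
17 | (2Z,6E)-9-[(1R,4R,6S)-2-[(TBS-oxy)methyl]-4-hydroxy-3-iodo-1,6-dimethylcyclohex-2-en-1-yl]-3,7-dimethylnona-2,6-dien-1-yl acetate | CC(=O)OC/C=C(C)\CC/C=C(C)/CC[C@]1(C)[C@@H](C)C[C@@H](O)C(I)=C1CO[Si](C)(C)C(C)(C)C | intermediate
18 | (2Z)-5-[(2R,3R)-3-{2-[(1R,4R,6S)-2-[(TBS-oxy)methyl]-4-hydroxy-3-iodo-1,6-dimethylcyclohex-2-en-1-yl]ethyl}-3-methyloxiran-2-yl]-3-methylpent-2-en-1-yl acetate | CC(=O)OC/C=C(C)\CC[C@H]1O[C@]1(C)CC[C@]2(C)[C@@H](C)C[C@@H](O)C(I)=C2CO[Si](C)(C)C(C)(C)C | intermediate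
19 | (2Z)-5-[(2R,3R)-3-{2-[(1R,4R,6S)-4-hydroxy-2-(hydroxymethyl)-3-iodo-1,6-dimethylcyclohex-2-en-1-yl]ethyl}-3-methyloxiran-2-yl]-3-methylpent-2-en-1-yl acetate | CC(=O)OC/C=C(C)\CC[C@H]1O[C@]1(C)CC[C@]2(C)[C@@H](C)C[C@@H](O)C(I)=C2CO | intermediate
20 | (2Z,6R)-6-hydroxy-6-[(3S,5aR,6S,8R)-8-hydroxy-9-iodo-3,5a,6-trimethyl-1,3,4,5,5a,6,7,8-octahydro-2-benzoxepin-3-yl]-3-methylhex-2-en-1-yl acetate | CC(=O)OC/C=C(C)\CC[C@@H](O)[C@]1(C)CC[C@]2(C)[C@@H](C)C[C@@H](O)C(I)=C2CO1 | intermediate
21 | (2Z,6R)-6-[(3S,5aR,6S,8R)-9-iodo-3,5a,6-trimethyl-8-(triethylsilyloxy)-1,3,4,5,5a,6,7,8-octahydro-2-benzoxepin-3-yl]-3-methyl-6-(triethylsilyloxy)hex-2-en-1-yl acetate | CC(=O)OC/C=C(C)\CC[C@@H](O[Si](CC)(CC)CC)[C@]1(C)CC[C@]2(C)[C@@H](C)C[C@@H](O[Si](CC)(CC)CC)C(I)=C2CO1 | intermediate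
22 | (2Z,6R)-6-[(3S,5aR,6S,8R)-9-iodo-3,5a,6-trimethyl-8-(triethylsilyloxy)-1,3,4,5,5a,6,7,8-octahydro-2-benzoxepin-3-yl]-3-methyl-6-(triethylsilyloxy)hex-2-en-1-ol | OC/C=C(C)\CC[C@@H](O[Si](CC)(CC)CC)[C@]1(C)CC[C@]2(C)[C@@H](C)C[C@@H](O[Si](CC)(CC)CC)C(I)=C2CO1 | intermediate
23 | [(2S,3R)-3-methyl-3-{(3R)-3-(triethylsilyloxy)-3-[(3S,5aR,6S,8R)-9-iodo-3,5a,6-trimethyl-8-(triethylsilyloxy)-1,3,4,5,5a,6,7,8-octahydro-2-benzoxepin-3-yl]propyl}oxiran-2-yl]methanol | OC[C@@H]1O[C@]1(C)CC[C@@H](O[Si](CC)(CC)CC)[C@]2(C)CC[C@]3(C)[C@@H](C)C[C@@H](O[Si](CC)(CC)CC)C(I)=C3CO2 | intermediate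
24 | (2R,3R)-3-methyl-3-{(3R)-3-(triethylsilyloxy)-3-[(3S,5aR,6S,8R)-9-iodo-3,5a,6-trimethyl-8-(triethylsilyloxy)-1,3,4,5,5a,6,7,8-octahydro-2-benzoxepin-3-yl]propyl}oxirane-2-carbaldehyde | O=C[C@@H]1O[C@]1(C)CC[C@@H](O[Si](CC)(CC)CC)[C@]2(C)CC[C@]3(C)[C@@H](C)C[C@@H](O[Si](CC)(CC)CC)C(I)=C3CO2 | intermediate
25 | macrocyclic epoxy alcohol: C2 carbinol (both epimers) of ketone 26, C7 and C14 O-TES, cis C3/C4 epoxide, C8–O–C20 oxepane, C1=C15 alkene | OC1[C@@H]2O[C@]2(C)CC[C@@H](O[Si](CC)(CC)CC)[C@]3(C)CC[C@]4(C)[C@@H](C)C[C@@H](O[Si](CC)(CC)CC)C1=C4CO3 | intermediate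
26 | 7,14-bis-O-triethylsilyl ether of the target, (3R,4R,7R,8S,11R,12S,14R) in the locant key | O=C1[C@@H]2O[C@]2(C)CC[C@@H](O[Si](CC)(CC)CC)[C@]3(C)CC[C@]4(C)[C@@H](C)C[C@@H](O[Si](CC)(CC)CC)C1=C4CO3 | intermediate
27 | CNP0316768.3: (3R,4R,7R,8S,11R,12S,14R)-3,4-epoxy-7,14-dihydroxy-8,20-oxy-bridged macrocyclic 1(15)-en-2-one of the locant key (C4, C8, C11, C12 methyls) | O=C1[C@@H]2O[C@]2(C)CC[C@@H](O)[C@]3(C)CC[C@]4(C)[C@@H](C)C[C@@H](O)C1=C4CO3 | target

## Step count and risks

Total steps: 20. Longest linear sequence: 18 steps (steps 1–4, then 7–20); the chain branch (steps 5–6) joins at step 7.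

Step 3 (the proposed Diels–Alder reaction) is the least certain step. An α,β-disubstituted enal is a sluggish dienophile, and Mukaiyama aldol addition at the carbonyl or protodesilylation of 4 may compete. The fallback sets out from 4 and 5 and comes back at 6. It replaces the Brønsted-acid/silylium ion-pair organocatalysis by covalent chiral Lewis-acid catalysis with a triflimide-activated CBS-type oxazaborolidine (cationic boron, 10–20 mol %, CH2Cl2, −78 °C). This catalyst class is documented for 2-substituted enals with 2-silyloxydienes, and the partners are unchanged, so no new compound arises (F0).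

Step 7 (trans-selective B-alkyl Suzuki coupling on the 1,1-dibromoalkene) may suffer from slow transmetalation of the β-quaternary alkylborane and from double coupling. The fallback sets out from 7 and 11 and comes back at 13. It changes the organometallic partner from boron to zinc: hydrozirconation of 7 with Cp2Zr(H)Cl in THF gives the alkylzirconocene chloride F1. Transmetalation with ZnCl2 gives the alkylzinc chloride F2. This is coupled with 11 under Pd(DPEphos)Cl2 catalysis, the documented protocol for trans-selective monoalkylation of 1,1-dibromoalkenes with alkylzincs, to give 13.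

Step 18 (macrocyclisation) combines a hindered tetrasubstituted alkenyl iodide, a reducible α,β-epoxy aldehyde and a strained bicyclic product. The fallback sets out from 22 and comes back at 25. It postpones epoxidation until after ring closure: MnO2 oxidation of 22 gives the (Z)-enal F3. The same CrCl2/NiCl2 macrocyclisation, now on a robust enal, gives the macrocyclic bis-allylic alcohol F4. Hydroxyl-directed cis-specific epoxidation of the C3=C4 alkene with VO(acac)2 and t-BuOOH then gives 25. In this variant the epoxide face is relayed from the C2 carbinol, so the C2 epimers of F4 are separated and only the one that delivers the (3S,4R)-epoxide is carried on.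

## Further compounds

F0 | step 3 | none | none
F1 | step 7 | alkylzirconocene chloride Cp2Zr(Cl)CH2CH2–ring (ring as in 12) | Cl[Zr](CC[C@]1(C)[C@@H](C)CC(O[Si](C)(C)C(C)(C)C)=C[C@@H]1CO[Si](C)(C)C(C)(C)C)(C1C=CC=C1)C1C=CC=C1
F2 | step 7 | alkylzinc chloride ClZnCH2CH2–ring (ring as in 12) | Cl[Zn]CC[C@]1(C)[C@@H](C)CC(O[Si](C)(C)C(C)(C)C)=C[C@@H]1CO[Si](C)(C)C(C)(C)C
F3 | step 18 | (2Z,6R)-6-[(3S,5aR,6S,8R)-9-iodo-3,5a,6-trimethyl-8-(triethylsilyloxy)-1,3,4,5,5a,6,7,8-octahydro-2-benzoxepin-3-yl]-3-methyl-6-(triethylsilyloxy)hex-2-enal | O=C/C=C(C)\CC[C@@H](O[Si](CC)(CC)CC)[C@]1(C)CC[C@]2(C)[C@@H](C)C[C@@H](O[Si](CC)(CC)CC)C(I)=C2CO1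
F4 | step 18 | macrocyclic bis-allylic alcohol: 25 with a (Z)-C3=C4 alkene in place of the epoxide (C2 epimers) | OC1/C=C(C)\CC[C@@H](O[Si](CC)(CC)CC)[C@]2(C)CC[C@]3(C)[C@@H](C)C[C@@H](O[Si](CC)(CC)CC)C1=C3CO2
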